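**Retrosynthetic overview**

1. Target ⇒ Shi epoxidation of C10=C11 ⇒ tris-angelate; its three (Z)-2-methylbut-2-enoates ⇒ angelic anhydride, first on the C8 alcohol, then on the unmasked C1/C2 diol; the C7(=C14H2)–C8 unit ⇒ Ni/Cr coupling of a C7 alkenyl triflate with 4-methylpent-3-enal, C8 then fixed by oxidation and CBS reduction.
2. Oxirane C3–C4 ⇒ hydroxyl-directed epoxidation of an all-cis cyclohex-3-ene-1,2-diol; C6 ⇒ epimerised through a temporary γ-lactone between the C7 carboxyl and the C2 hydroxyl.
3. cis-1,2-Diol with C3=C4 ⇒ 7-oxabicyclo[2.2.1]heptene: exo hydroboration puts oxygen on C2, the derived C2 ketone expels the bridge oxygen from C4, and a reagent-controlled reduction returns the C2 alcohol.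
4. 7-Oxabicyclo[2.2.1]heptene ⇒ 3-methylfuran + 3-acryloyloxazolidin-2-one by a catalytic enantioselective, dearomatising Diels–Alder reaction. Enabling feature: in the carbocycle C1–C6 the oxygen-bearing carbons C1 and C4 are 1,4-related on one face, C3 carries the methyl group and C6 (para to C3) the side-chain carbon, so the ring is a ring-opened furan/acrylate adduct.
5. Order of ring formation: carbocycle C1–C6 (with temporary C1–O–C4 bridge) → temporary lactone (C7–O–C2) → oxirane C3/C4 → oxirane C10/C11.

Key step: step 1

Remark on numbering: atoms keep the bisabolane numbering of the target: ring C1 (acyloxy, next to C6), C2 (acyloxy), C3 (C–CH3), C4, C5 (CH2), C6 (side-chain carbon); side chain C7 (=C14H2), C8, C9, C10, C11. β is the ring face that carries the C1 oxygen, α the opposite face. Plain numbers are compounds.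

Assumption: 3-methylfuran is taken to follow the facial sense established for furan under copper bis(oxazoline) catalysis, which calls for the (R,R)-ligand here.

**Step 1**
Reactants: 1 3-methylfuran; 2 3-acryloyl-1,3-oxazolidin-2-one
Product: 3 3-[(1R,2R,4R)-5-methyl-7-oxabicyclo[2.2.1]hept-5-ene-2-carbonyl]-1,3-oxazolidin-2-one (carbonyl endo)
Conditions: [Cu((R,R)-t-Bu-box)](SbF6)2 (5 mol %), 1 (5 equiv), CH2Cl2, −78 °C; endo adduct crystallised free of the minor exo adduct, which has the opposite C1 configuration
Reagents that add atoms: none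
Why: Lewis-acid-catalysed normal-electron-demand Diels–Alder reaction in which 3-methylfuran is dearomatised as the 4π component; the acrylimide is chelated through both carbonyl groups to the square-planar divalent-copper centre of [Cu((R,R)-t-Bu-box)](SbF6)2 in its s-cis form, so that one tert-butyl group blocks one π-face of the alkene. The closest known reaction type is the enantioselective cycloaddition of furan itself with 3-acryloyloxazolidin-2-one under copper bis(oxazoline) catalysis. The six-membered carbocycle C1–C6 is closed intermolecularly by suprafacial formation of the C1–C6 and C4–C5 bonds (concerted but asynchronous, C4–C5 leading), and the furan oxygen thereby becomes a temporary one-atom bridge between C1 and C4 (7-oxabicyclo[2.2.1]heptene). C6 is set by the catalyst-differentiated face of the dienophile, and C1 and C4 follow from the endo transition state (carbonyl under the diene, kinetic control at −78 °C), so the configuration of C1, the centre that is carried into the target, is catalyst-controlled. The step needs regioselectivity, secured by the C3 methyl group, which makes the adjacent furan α-carbon (C4) the most nucleophilic terminus so that it bonds to the β-carbon of the acrylimide (methyl and acyl para), and it needs kinetic control, secured by the low temperature, which suppresses cycloreversion and Friedel–Crafts-type conjugate addition. The endo (6α) position of the acyl group is not that of the target and is inverted on purpose in step 7.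

**Step 2**
Reactants: 3
Product: 4 methyl (1R,2R,4R)-5-methyl-7-oxabicyclo[2.2.1]hept-5-ene-2-carboxylate (ester endo)
Conditions: MeOH, Sm(OTf)3 (10 mol %), rt
Reagents that add atoms: methanol, CO
Why: Lewis-acid-catalysed alcoholysis (transesterification) of the chelating N-acyloxazolidinone under non-basic conditions, which leaves the α-carbon C6 and the base-sensitive oxygen bridge untouched; the ester is wanted because it is far less acidic than the ketone that must enolise selectively in step 5.

**Step 3**
Reactants: 4
Product: 6 methyl 6-exo-hydroxy-5-endo-methyl-7-oxabicyclo[2.2.1]heptane-2-endo-carboxylate, via alkylborane 5 (not isolated)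
Conditions: BH3·THF (1.0 equiv), THF, 0 °C; then NaBO3·4H2O, H2O, rt
Reagents that add atoms: borane–tetrahydrofuran, B.C1CCOC1; sodium perborate tetrahydrate, [Na+].[Na+].O[B-]1(O)OO[B-](O)(O)OO1
Why: Hydroboration–oxidation: borane adds to the strained trisubstituted alkene from the exo face (the side of the oxygen bridge) with boron on the less substituted carbon C2, and oxidation with retention gives the C2 alcohol exo, i.e. cis (β) to the C1–O bond; the C3 centre made here is erased in step 5.

**Step 4**
Reactants: 6
Product: 7 methyl 5-endo-methyl-6-oxo-7-oxabicyclo[2.2.1]heptane-2-endo-carboxylate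
Conditions: Dess–Martin periodinane, NaHCO3, CH2Cl2, 0 °C to rt
Reagents that add atoms: none
Why: Dess–Martin oxidation of the secondary alcohol under buffered conditions gives the bicyclic C2 ketone, whose only enolisable α-position is C3 because the other α-carbon is the bridgehead C1.

**Step 5**
Reactants: 7
Product: 8 methyl 4-methyl-5-oxo-6-(trimethylsilyloxy)cyclohex-3-ene-1-carboxylate (target numbering: 1β-OSiMe3, C2 ketone, C3=C4, 6α-CO2Me)
Conditions: Me3SiOTf (1.3 equiv), Et3N (2 equiv), CH2Cl2, −20 to 0 °C
Reagents that add atoms: trimethylsilyl trifluoromethanesulfonate, C[Si](C)(C)OS(=O)(=O)C(F)(F)F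
Why: β-Elimination (E1cB-type opening of a 7-oxabicyclo[2.2.1]heptan-2-one) promoted by silyl triflate and amine: the ketone forms its silyl enol ether towards C3, the silylated bridge oxygen is expelled from C4 with release of ring strain, and the C3=C4 enone results with the former bridge oxygen left on C1 as a silyl ether of unchanged configuration; the much less acidic ester does not enolise, so opening towards C1 does not compete.

**Step 6**
Reactants: 8
Product: 10 methyl 5,6-dihydroxy-4-methylcyclohex-3-ene-1-carboxylate (target numbering: 1β,2β-diol; 6α-CO2Me), via silyl ether 9 (not isolated)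
Conditions: (R)-2-methyl-CBS-oxazaborolidine (0.2 equiv), catecholborane (1.5 equiv), toluene, −78 °C; then MeOH, citric acid, rt
Reagents that add atoms: none
Why: Corey–Bakshi–Shibata reduction: the (R)-oxazaborolidine, which treats the alkenyl carbon C3 as the large and C1 as the small substituent, delivers hydride to the α face of the C2 carbonyl (also the face anti to the C1 silyloxy group, a matched case) and sets C2–OH β, cis to C1–O; methanolic citric acid then cleaves the borate and the labile silyl ether.

**Step 7**
Reactants: 10
Product: 11 8-hydroxy-4-methyl-6-oxabicyclo[3.2.1]oct-3-en-7-one (C7 carbonyl bridged from C6 to the 2β oxygen; 1β-OH free and syn to the lactone bridge)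
Conditions: 1,5,7-triazabicyclo[4.4.0]dec-5-ene (TBD, 0.3 equiv), toluene, 80 °C, 4 Å molecular sieves
Reagents that add atoms: none
Why: Base-mediated epimerisation with lactone trapping: reversible enolisation of the ester inverts C6, and since only the 6β epimer can acylate the 2β hydroxyl, the mixture drains into the bridged γ-lactone, which fixes C6 cis to the C1 and C2 oxygens (thermodynamic control through a temporary ring); the free C1 hydroxyl keeps the competing β-elimination slow.

**Step 8**
Reactants: 11
Product: 12 5,6-dihydroxy-N-methoxy-N,4-dimethylcyclohex-3-ene-1-carboxamide, all-cis (target numbering: 1β,2β-diol; 6β-amide)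
Conditions: MeNH(OMe), AlMe3, CH2Cl2, 0 °C to rt; aqueous potassium sodium tartrate work-up
Reagents that add atoms: N,O-dimethylhydroxylamine, CNOC
Why: Aminolysis of the lactone by the aluminium amide (Weinreb amide formation) opens the temporary ring without touching C6, because the amide α-hydrogen is not acidic enough to epimerise under these conditions.

**Step 9**
Reactants: 12
Product: 13 N-methoxy-N-methylamide of 1β,2β-dihydroxy-3β,4β-epoxy-3-methylcyclohexane-6β-carboxylic acid (target numbering)
Conditions: VO(acac)2 (5 mol %), t-BuOOH, CH2Cl2, 0 °C to rt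
Reagents that add atoms: tert-butyl hydroperoxide, CC(C)(C)OO
Why: Vanadium-catalysed hydroxyl-directed epoxidation: the peroxide bound to vanadium at the allylic 2β hydroxyl (assisted by the homoallylic 1β hydroxyl) is delivered to the β face of the only alkene and sets C3 and C4 as the cis epoxy alcohol.

**Step 10**
Reactants: 13
Product: 14 1,2-bis(triethylsilyl) ether of 13
Conditions: Et3SiCl (3 equiv), imidazole, DMAP (cat.), DMF, rt
Reagents that add atoms: chlorotriethylsilane, CC[Si](Cl)(CC)CC
Why: Silylation with silyl chloride and imidazole masks both hydroxyls for the strongly basic steps that follow and, being free of Lewis acid, does not endanger the epoxide.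

**Step 11**
Reactants: 14
Product: 15 methyl ketone: 1-[1β,2β-bis(triethylsilyloxy)-3β,4β-epoxy-3-methylcyclohex-6β-yl]ethanone (target numbering)
Conditions: MeMgBr (3 equiv), THF, −20 to 0 °C
Reagents that add atoms: methylmagnesium bromide, C[Mg]Br
Why: Weinreb ketone synthesis: the Grignard reagent gives a magnesium-chelated tetrahedral intermediate that releases the methyl ketone only on work-up, so over-addition is excluded, and the cold, short reaction leaves the epoxide intact.

**Step 12**
Reactants: 15
Product: 16 alkenyl triflate: 1-[1β,2β-bis(triethylsilyloxy)-3β,4β-epoxy-3-methylcyclohex-6β-yl]ethenyl trifluoromethanesulfonate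
Conditions: KN(SiMe3)2 (1.2 equiv), THF, −78 °C; then PhNTf2
Reagents that add atoms: N-phenylbis(trifluoromethanesulfonimide), FC(F)(F)S(=O)(=O)N(c1ccccc1)S(=O)(=O)C(F)(F)F
Why: Kinetic enolate triflation: the bulky amide base removes a proton from the unhindered methyl group and not from the C6 methine, so C6 is not epimerised, and O-sulfonylation gives the 2-triflyloxy-1-alkene that carries the future C14 methylene.

**Step 13**
Reactants: 17 4-methylpent-3-en-1-ol
Product: 18 4-methylpent-3-enal
Conditions: Dess–Martin periodinane, NaHCO3, CH2Cl2, 0 °C; used at once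
Reagents that add atoms: none
Why: Dess–Martin oxidation of the homoallylic alcohol under buffered conditions gives the β,γ-unsaturated aldehyde without migration of the double bond into conjugation.

**Step 14**
Reactants: 16; 18
Product: 19 allylic alcohols, both C8 epimers: C6–C7(=C14H2)–C8H(OH)–CH2–CH=C(CH3)2 on the bis-silylated epoxy ring of 16
Conditions: CrCl2 (4 equiv), NiCl2 (2 mol %), DMF, rt
Reagents that add atoms: none
Why: Nozaki–Hiyama–Kishi coupling: nickel inserts into the alkenyl C–O bond, the alkenyl group passes to chromium and adds chemoselectively to the aldehyde, forming the C7–C8 bond next to the 1,1-disubstituted alkene in the presence of the epoxide and the silyl ethers; C8 is formed without control, which does not matter because it is oxidised in step 15.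

**Step 15**
Reactants: 19
Product: 20 enone: C6–C7(=C14H2)–C8(=O)–CH2–CH=C(CH3)2 on the same ring
Conditions: Dess–Martin periodinane, NaHCO3, CH2Cl2, 0 °C
Reagents that add atoms: none
Why: Dess–Martin oxidation of the allylic alcohols converges both C8 epimers on one cross-conjugated enone under buffered conditions that do not move the β,γ-double bond.

**Step 16**
Reactants: 20
Product: 21 (8S)-allylic alcohol
Conditions: (R)-2-methyl-CBS-oxazaborolidine (0.3 equiv), catecholborane (1.5 equiv), toluene, −78 °C; then MeOH
Reagents that add atoms: none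
Why: Corey–Bakshi–Shibata reduction: with the fully substituted alkenyl carbon C7 as the large and the C9 methylene as the small substituent, the (R)-oxazaborolidine directs 1,2-hydride delivery to the face that gives the (8S) alcohol (reagent control).

**Step 17**
Reactants: 21 (8S)-allylic alcohol; 22 angelic anhydride [(Z)-2-methylbut-2-enoic anhydride]
Product: 23 8-angelate: (8S)-8-(angeloyloxy)-1β,2β-bis(triethylsilyloxy)-3β,4β-epoxybisabola-7(14),10-diene
Conditions: LiN(SiMe3)2 (1.1 equiv), THF, −78 °C; then 22 (1.5 equiv), −78 to 0 °C; aqueous NH4Cl work-up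
Reagents that add atoms: none
Why: Stereoconservative O-acylation of a lithium alkoxide with the symmetrical anhydride (nucleophilic acyl substitution): the only free hydroxyl, the allylic one at C8, is deprotonated and acylated in the cold without any nucleophilic catalyst, so no reversible conjugate addition can turn the (Z)-2-methylbut-2-enoyl group into its (E) isomer, and since no bond to the C8 carbon is broken its configuration is retained.

**Step 18**
Reactants: 23
Product: 24 diol 8-angelate: (8S)-8-(angeloyloxy)-3β,4β-epoxybisabola-7(14),10-diene-1β,2β-diol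
Conditions: Bu4NF, AcOH, THF, 0 °C to rt
Reagents that add atoms: none
Why: Fluoride-mediated cleavage of both triethylsilyl ethers (desilylation), buffered with acetic acid so that the liberated alkoxides can neither attack the epoxide nor cleave the C8 ester or isomerise its (Z) double bond.

**Step 19**
Reactants: 24; 22 angelic anhydride
Product: 25 tris-angelate: (8S)-1β,2β,8-tris(angeloyloxy)-3β,4β-epoxybisabola-7(14),10-diene
Conditions: LiN(SiMe3)2 (2.0 equiv), THF, −78 °C; then 22 (4 equiv), −78 to 0 °C; aqueous NH4Cl work-up
Reagents that add atoms: none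
Why: Twofold O-acylation of the dilithium alkoxide of the cis-1,2-diol with the anhydride under the stereoconservative conditions of step 17: the C2 alkoxide is cis to the oxirane oxygen and cannot attack C3 from the rear, so no Payne-type epoxide migration is possible, any acyl transfer between oxygens is without consequence because all three esters are the same and the anhydride is in excess, and the absence of a nucleophilic catalyst keeps the enoates (Z).

**Step 20**
Reactants: 25
Product: 26 target, (1S,2S,3R,4R,6R,8S,10R)-1,2,8-tris(angeloyloxy)-3,4:10,11-diepoxybisabol-7(14)-ene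
Conditions: D-fructose-derived Shi ketone (0.3 equiv), Oxone (2KHSO5·KHSO4·K2SO4), K2CO3, Bu4NHSO4, MeCN/dimethoxymethane/aqueous Na2B4O7 buffer, 0 °C
Reagents that add atoms: potassium peroxymonosulfate, [K+].[O-]S(=O)(=O)OO
Why: Shi epoxidation: the chiral dioxirane formed from the D-fructose-derived ketone reacts through the spiro transition state only with the electron-rich trisubstituted C10=C11 alkene (the 1,1-disubstituted alkene next to an ester and the three enoates are too electron-poor) and sets C10 as (R) by reagent control.

**Compound list**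

1 | 3-methylfuran | Cc1ccoc1 | starting material
2 | 3-acryloyl-1,3-oxazolidin-2-one | C=CC(=O)N1CCOC1=O | starting material
3 | 3-[(1R,2R,4R)-5-methyl-7-oxabicyclo[2.2.1]hept-5-ene-2-carbonyl]-1,3-oxazolidin-2-one (carbonyl endo) | O=C(N1CCOC1=O)[C@@H]1C[C@H]2O[C@@H]1C=C2C | intermediate
4 | methyl (1R,2R,4R)-5-methyl-7-oxabicyclo[2.2.1]hept-5-ene-2-carboxylate (ester endo) | COC(=O)[C@@H]1C[C@H]2O[C@@H]1C=C2C | intermediate
5 | alkylborane: methyl 6-exo-boranyl-5-endo-methyl-7-oxabicyclo[2.2.1]heptane-2-endo-carboxylate | COC(=O)[C@@H]1C[C@H]2O[C@@H]1[C@H](B)[C@H]2C | intermediate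
6 | methyl 6-exo-hydroxy-5-endo-methyl-7-oxabicyclo[2.2.1]heptane-2-endo-carboxylate | COC(=O)[C@@H]1C[C@H]2O[C@@H]1[C@H](O)[C@H]2C | intermediate
7 | methyl 5-endo-methyl-6-oxo-7-oxabicyclo[2.2.1]heptane-2-endo-carboxylate | COC(=O)[C@@H]1C[C@H]2O[C@@H]1C(=O)[C@H]2C | intermediate
8 | methyl 4-methyl-5-oxo-6-(trimethylsilyloxy)cyclohex-3-ene-1-carboxylate (1β-OSiMe3, 6α-CO2Me, trans) | COC(=O)[C@@H]1CC=C(C)C(=O)[C@H]1O[Si](C)(C)C | intermediate
9 | silyl ether: methyl 5-hydroxy-4-methyl-6-(trimethylsilyloxy)cyclohex-3-ene-1-carboxylate (1β-OSiMe3, 2β-OH, 6α-CO2Me) | COC(=O)[C@@H]1CC=C(C)[C@@H](O)[C@H]1O[Si](C)(C)C | intermediate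
10 | methyl 5,6-dihydroxy-4-methylcyclohex-3-ene-1-carboxylate (1β,2β-diol; 6α-CO2Me) | COC(=O)[C@@H]1CC=C(C)[C@@H](O)[C@H]1O | intermediate
11 | 8-hydroxy-4-methyl-6-oxabicyclo[3.2.1]oct-3-en-7-one (hydroxyl syn to the lactone bridge) | O=C1O[C@@H]2C(C)=CC[C@H]1[C@@H]2O | intermediate
12 | 5,6-dihydroxy-N-methoxy-N,4-dimethylcyclohex-3-ene-1-carboxamide, all-cis (1β,2β-diol; 6β-amide) | CON(C)C(=O)[C@H]1CC=C(C)[C@@H](O)[C@H]1O | intermediate
13 | N-methoxy-N-methylamide of 1β,2β-dihydroxy-3β,4β-epoxy-3-methylcyclohexane-6β-carboxylic acid | CON(C)C(=O)[C@H]1C[C@H]2O[C@@]2(C)[C@@H](O)[C@H]1O | intermediate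
14 | 1,2-bis(triethylsilyl) ether of 13 | CON(C)C(=O)[C@H]1C[C@H]2O[C@@]2(C)[C@@H](O[Si](CC)(CC)CC)[C@H]1O[Si](CC)(CC)CC | intermediate
15 | 1-[1β,2β-bis(triethylsilyloxy)-3β,4β-epoxy-3-methylcyclohex-6β-yl]ethanone | CC(=O)[C@H]1C[C@H]2O[C@@]2(C)[C@@H](O[Si](CC)(CC)CC)[C@H]1O[Si](CC)(CC)CC | intermediate
16 | 1-[1β,2β-bis(triethylsilyloxy)-3β,4β-epoxy-3-methylcyclohex-6β-yl]ethenyl trifluoromethanesulfonate | C=C(OS(=O)(=O)C(F)(F)F)[C@H]1C[C@H]2O[C@@]2(C)[C@@H](O[Si](CC)(CC)CC)[C@H]1O[Si](CC)(CC)CC | intermediate
17 | 4-methylpent-3-en-1-ol | CC(C)=CCCO | starting material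
18 | 4-methylpent-3-enal | CC(C)=CCC=O | intermediate
19 | 1β,2β-bis(triethylsilyloxy)-3β,4β-epoxybisabola-7(14),10-dien-8-ol, both C8 epimers | C=C(C(O)CC=C(C)C)[C@H]1C[C@H]2O[C@@]2(C)[C@@H](O[Si](CC)(CC)CC)[C@H]1O[Si](CC)(CC)CC | intermediate
20 | 1β,2β-bis(triethylsilyloxy)-3β,4β-epoxybisabola-7(14),10-dien-8-one | C=C(C(=O)CC=C(C)C)[C@H]1C[C@H]2O[C@@]2(C)[C@@H](O[Si](CC)(CC)CC)[C@H]1O[Si](CC)(CC)CC | intermediate
21 | (8S)-1β,2β-bis(triethylsilyloxy)-3β,4β-epoxybisabola-7(14),10-dien-8-ol | C=C([C@H](CC=C(C)C)O)[C@H]1C[C@H]2O[C@@]2(C)[C@@H](O[Si](CC)(CC)CC)[C@H]1O[Si](CC)(CC)CC | intermediate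
22 | angelic anhydride, (Z)-2-methylbut-2-enoic anhydride | C/C=C(/C)C(=O)OC(=O)/C(C)=C\C | starting material
23 | (8S)-8-(angeloyloxy)-1β,2β-bis(triethylsilyloxy)-3β,4β-epoxybisabola-7(14),10-diene | C=C([C@H](CC=C(C)C)OC(=O)/C(C)=C\C)[C@H]1C[C@H]2O[C@@]2(C)[C@@H](O[Si](CC)(CC)CC)[C@H]1O[Si](CC)(CC)CC | intermediate
24 | (8S)-8-(angeloyloxy)-3β,4β-epoxybisabola-7(14),10-diene-1β,2β-diol | C=C([C@H](CC=C(C)C)OC(=O)/C(C)=C\C)[C@H]1C[C@H]2O[C@@]2(C)[C@@H](O)[C@H]1O | intermediate
25 | (8S)-1β,2β,8-tris(angeloyloxy)-3β,4β-epoxybisabola-7(14),10-diene | C=C([C@H](CC=C(C)C)OC(=O)/C(C)=C\C)[C@H]1C[C@H]2O[C@@]2(C)[C@@H](OC(=O)/C(C)=C\C)[C@H]1OC(=O)/C(C)=C\C | intermediate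
26 | (1S,2S,3R,4R,6R,8S,10R)-1,2,8-tris(angeloyloxy)-3,4:10,11-diepoxybisabol-7(14)-ene (CNP0258231.4) | C=C([C@H](C[C@H]1OC1(C)C)OC(=O)/C(C)=C\C)[C@H]1C[C@H]2O[C@@]2(C)[C@@H](OC(=O)/C(C)=C\C)[C@H]1OC(=O)/C(C)=C\C | target

**Step count**

Total step count: 20. Longest linear sequence: 19 steps (steps 1–12 and 14–20, from 3-methylfuran); step 13 prepares the aldehyde fragment.

**Steps most likely to fail**

Step 1. What may go wrong: Friedel–Crafts-type conjugate addition of the furan C2 position to the activated acrylimide in place of cycloaddition, partial loss of regiocontrol, and cycloreversion on warming that erodes the endo preference and the enantiomeric purity. The fallback sets out from 1 and returns at 4. Compound 1 is combined with 2-bromoacrolein under catalysis by the oxazaborolidine made from N-tosyl-(S)-tryptophan and butylboronic acid (CH2Cl2, −78 °C). This 2-substituted enal reacts through a transition state that places the formyl group exo and should give (1R,2R,4R)-2-bromo-5-methyl-7-oxabicyclo[2.2.1]hept-5-ene-2-carbaldehyde F1, in which the bromine also blocks any enolisation. Pinnick oxidation (NaClO2, NaH2PO4, 2-methylbut-2-ene) gives the bromo acid (1R,2R,4R)-2-bromo-5-methyl-7-oxabicyclo[2.2.1]hept-5-ene-2-carboxylic acid F2, and Me3SiCHN2 in MeOH gives its methyl ester F3. Radical debromination (Bu3SnH, Et3B, air, toluene, rt) delivers hydrogen to the exo face of the α-ester radical, which leaves the ester endo and gives 4.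

Step 7. What may go wrong: enolisation of the ester too slow compared with dehydration of the β-hydroxy ester (followed by aromatisation) or retro-aldol ring cleavage, so that the lactone does not form cleanly. The fallback sets out from 10 and returns at 12, replacing thermodynamic trapping by kinetic protonation. Compound 10 is converted into its acetonide, methyl 1β,2β-(isopropylidenedioxy)-3-methylcyclohex-3-ene-6α-carboxylate F4 (2,2-dimethoxypropane, pyridinium p-toluenesulfonate). The ester enolate is formed with LiN(iPr)2 in THF at −78 °C and protonated at that temperature with 2,6-di-tert-butylphenol on the convex α face, anti to the dioxolane, which should give the 6β epimer F5. The aluminium amide from AlMe3 and MeNH(OMe) converts F5 into the Weinreb amide acetonide F6, and 80 % aqueous acetic acid removes the acetonide to give 12.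

Step 19. What may go wrong: incomplete acylation of the hindered vicinal C1/C2 oxygens, whose dilithium alkoxide may aggregate, and Z-to-E isomerisation of angeloyl groups (angelate to tiglate) if surplus amide base deprotonates an enoate at its γ position. The fallback sets out from 24 and returns at 25, building the two missing (Z)-enoates on the substrate. Steglich esterification of 24 with 2-[bis(2,2,2-trifluoroethoxy)phosphoryl]propanoic acid (DCC, DMAP, CH2Cl2) gives the 1,2-bis(phosphonopropanoate) of 24 F7. Twofold Still–Gennari olefination (KN(SiMe3)2, 18-crown-6, acetaldehyde, THF, −78 °C) then forms the two (Z)-2-methylbut-2-enoates and gives 25.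

**Further compounds**

F1 | step 1 | (1R,2R,4R)-2-bromo-5-methyl-7-oxabicyclo[2.2.1]hept-5-ene-2-carbaldehyde (formyl exo) | O=C[C@@]1(Br)C[C@H]2O[C@@H]1C=C2C
F2 | step 1 | (1R,2R,4R)-2-bromo-5-methyl-7-oxabicyclo[2.2.1]hept-5-ene-2-carboxylic acid | OC(=O)[C@@]1(Br)C[C@H]2O[C@@H]1C=C2C
F3 | step 1 | methyl (1R,2R,4R)-2-bromo-5-methyl-7-oxabicyclo[2.2.1]hept-5-ene-2-carboxylate | COC(=O)[C@@]1(Br)C[C@H]2O[C@@H]1C=C2C
F4 | step 7 | methyl 1β,2β-(isopropylidenedioxy)-3-methylcyclohex-3-ene-6α-carboxylate (acetonide of 10) | COC(=O)[C@@H]1CC=C(C)[C@H]2OC(C)(C)O[C@@H]12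
F5 | step 7 | methyl 1β,2β-(isopropylidenedioxy)-3-methylcyclohex-3-ene-6β-carboxylate | COC(=O)[C@H]1CC=C(C)[C@H]2OC(C)(C)O[C@@H]12
F6 | step 7 | N-methoxy-N-methyl-1β,2β-(isopropylidenedioxy)-3-methylcyclohex-3-ene-6β-carboxamide | CON(C)C(=O)[C@H]1CC=C(C)[C@H]2OC(C)(C)O[C@@H]12
F7 | step 19 | 1,2-bis{2-[bis(2,2,2-trifluoroethoxy)phosphoryl]propanoate} of 24 | C=C([C@H](CC=C(C)C)OC(=O)/C(C)=C\C)[C@H]1C[C@H]2O[C@@]2(C)[C@@H](OC(=O)C(C)P(=O)(OCC(F)(F)F)OCC(F)(F)F)[C@H]1OC(=O)C(C)P(=O)(OCC(F)(F)F)OCC(F)(F)F
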